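**Plan** (labels: chromone O1, C2, C3, C4, C5–C8, ring A = benzo ring of the chromone; ring B = C1'–C6', with C1' on C3 and the furan oxygen on C2')
- Enabling feature: the furan ring ties ring B carbon C1' and its phenolic oxygen to C3 and C2, where C3 bears the ring A aroyl carbon C4 and C2 a heteroatom. This is the adduct of a ring B ortho-quinone methide, carrying the aroyl group on its methide carbon, with a one-carbon isocyanide.
- Retrosynthesis: the C5 methyl ether is cut first, then the pyranone bond O1–C2 (ring A phenol displacing an amine on C2). The furan bonds C3–C1', C2–C3 and C2–O are then cut together to a ring A arylglyoxal, a ring B chromenol and tert-butyl isocyanide.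
- Fragments: 2,4,6-trihydroxyacetophenone gains its dihydropyran by propargyl ether Claisen rearrangement and hydrogenation, and its acetyl group is oxidised to the glyoxal. 5-Bromosalicylaldehyde gives the chromene by a second propargyl Claisen rearrangement, and the bromide is then turned into the phenol.
- Forward ring order: dihydropyran on ring A and pyran on ring B, then the furan (three-component step), then the pyranone. The C5 methyl ether forces the pyranone to close on the oxygen next to the chroman methylene and is removed last.
- Stereochemistry: the target has no stereocentre and none has to be set; the one stereogenic intermediate (a carbinol) is racemic and transient.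

Key step: step 12

Remark: arylglyoxal 9 equilibrates with its hydrate; it is dried azeotropically with toluene before step 12 and is counted as one compound.

**Step 1**
Reactants: 1 2,4,6-trihydroxyacetophenone; 2 3-chloro-3-methylbut-1-yne
Product: 3 1-[2,6-dihydroxy-4-(2-methylbut-3-yn-2-yloxy)phenyl]ethanone
Conditions: 2 (1.1 equiv), K2CO3 (1.2 equiv), KI (0.2 equiv), CuI (5 mol %), acetone, 50 °C
Reagents that add atoms: none
Why: Copper-assisted Williamson-type O-alkylation with the tertiary propargylic chloride should take place on the C4 hydroxyl, the most acidic and least hindered of the three, as with 2,4-dihydroxyacetophenone; one equivalent of electrophile limits dialkylation.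

**Step 2**
Reactants: 3 1-[2,6-dihydroxy-4-(2-methylbut-3-yn-2-yloxy)phenyl]ethanone
Product: 4 1-[2-hydroxy-6-methoxy-4-(2-methylbut-3-yn-2-yloxy)phenyl]ethanone
Conditions: MeI (1.1 equiv), K2CO3 (1.2 equiv), acetone, rt
Reagents that add atoms: iodomethane, CI
Why: Williamson methylation of one of the two equivalent ortho hydroxyls; the second stays locked in a strong hydrogen bond to the acetyl carbonyl and should not be alkylated by a carbonate base at room temperature.

**Step 3**
Reactants: 4 1-[2-hydroxy-6-methoxy-4-(2-methylbut-3-yn-2-yloxy)phenyl]ethanone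
Product: 6 1-(5-hydroxy-7-methoxy-2,2-dimethyl-2H-chromen-6-yl)ethanone, via allenylphenol 5 (not isolated)
Conditions: N,N-diethylaniline, 180 °C, argon
Reagents that add atoms: none
Why: Aryl propargyl ether Claisen rearrangement followed by 1,5-hydrogen shift and 6π-oxa-electrocyclisation; as with chelated 2,4-dihydroxyacetophenone ethers the [3,3] shift should go to C3, between the chelated hydroxyl and the ether oxygen, and because that hydroxyl stays tied to the carbonyl the pyran closes on the former ether oxygen, so the free hydroxyl of 6 sits next to pyran carbon C4.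

**Step 4**
Reactants: 6 1-(5-hydroxy-7-methoxy-2,2-dimethyl-2H-chromen-6-yl)ethanone
Product: 7 1-(5-hydroxy-7-methoxy-2,2-dimethylchroman-6-yl)ethanone
Conditions: H2 (1 atm), Pd/C (10 %), EtOAc, rt
Reagents that add atoms: none
Why: Heterogeneous catalytic hydrogenation of the styrene-type cis double bond; the hindered, chelated aryl ketone and the aryl ethers should not be reduced at atmospheric pressure.

**Step 5**
Reactants: 7 1-(5-hydroxy-7-methoxy-2,2-dimethylchroman-6-yl)ethanone
Product: 8 1-[7-methoxy-5-(methoxymethoxy)-2,2-dimethylchroman-6-yl]ethanone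
Conditions: NaH (1.1 equiv), DMF, 0 °C; MOMCl (1.3 equiv), 0 °C to rt
Reagents that add atoms: chloromethyl methyl ether, COCCl
Why: Williamson etherification of the sodium phenoxide; one equivalent of hydride deprotonates only the phenol and not the methyl ketone, and this acetal is the one that the acid of step 13 removes to free the oxygen that becomes O1.

**Step 6**
Reactants: 8 1-[7-methoxy-5-(methoxymethoxy)-2,2-dimethylchroman-6-yl]ethanone
Product: 9 2-[7-methoxy-5-(methoxymethoxy)-2,2-dimethylchroman-6-yl]-2-oxoacetaldehyde
Conditions: SeO2 (1.5 equiv), 1,4-dioxane/H2O (20:1), 90 °C; filtration, azeotropic drying with toluene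
Reagents that add atoms: selenium dioxide, O=[Se]=O
Why: Riley oxidation of the aryl methyl ketone to the α-keto aldehyde through the enol and its selenium ester; with both ortho oxygens capped the glyoxal cannot close to a cyclic hemiacetal.

**Step 7**
Reactants: 10 5-bromo-2-hydroxybenzaldehyde
Product: 11 5-bromo-2-(methoxymethoxy)benzaldehyde
Conditions: MOMCl (1.3 equiv), K2CO3, acetone, rt
Reagents that add atoms: chloromethyl methyl ether, COCCl
Why: Williamson etherification of the phenoxide; the acetal should survive the base, heat and organolithium steps that follow and is removed by acid in step 13.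

**Step 8**
Reactants: 11 5-bromo-2-(methoxymethoxy)benzaldehyde
Product: 13 5-bromo-2-(methoxymethoxy)phenol, via aryl formate 12 (not isolated)
Conditions: mCPBA (1.3 equiv), CH2Cl2, rt; aq NaHCO3 wash; then K2CO3 (0.2 equiv), MeOH, rt
Reagents that add atoms: 3-chloroperbenzoic acid, OOC(=O)c1cccc(Cl)c1
Why: Baeyer–Villiger (Dakin-type) oxidation in which the ortho-alkoxy aryl group migrates in the Criegee intermediate to give the aryl formate, cleaved by methanolysis; the peracid is used at this stage because no alkene is present yet.

**Step 9**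
Reactants: 13 5-bromo-2-(methoxymethoxy)phenol; 2 3-chloro-3-methylbut-1-yne
Product: 14 4-bromo-1-(methoxymethoxy)-2-(2-methylbut-3-yn-2-yloxy)benzene
Conditions: 2 (1.5 equiv), K2CO3 (2 equiv), KI (0.2 equiv), CuI (5 mol %), acetone, 55 °C
Reagents that add atoms: none
Why: Copper-assisted Williamson-type etherification of the phenol with the tertiary propargylic chloride, the standard entry to aryl 1,1-dimethylpropargyl ethers.

**Step 10**
Reactants: 14 4-bromo-1-(methoxymethoxy)-2-(2-methylbut-3-yn-2-yloxy)benzene
Product: 16 5-bromo-8-(methoxymethoxy)-2,2-dimethyl-2H-chromene, via allenylphenol 15 (not isolated)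
Conditions: N,N-diethylaniline, 185 °C, argon
Reagents that add atoms: none
Why: Aryl propargyl ether Claisen rearrangement, 1,5-hydrogen shift and 6π-oxa-electrocyclisation; the [3,3] shift can only go to the one free ortho carbon (the other carries the methoxymethoxy group), which places bromine on C5 of the chromene, and a bromide, unlike a free hydroxyl, cannot take part in the ring closure.

**Step 11**
Reactants: 16 5-bromo-8-(methoxymethoxy)-2,2-dimethyl-2H-chromene
Product: 19 8-(methoxymethoxy)-2,2-dimethyl-2H-chromen-5-ol, via aryllithium 17 (not isolated), via dimethyl arylboronate 18 (not isolated)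
Conditions: n-BuLi (1.1 equiv), THF, −78 °C; B(OMe)3 (1.5 equiv), −78 to 0 °C; then H2O2 (30 %), NaOH (2 M), 0 °C to rt
Reagents that add atoms: hydrogen peroxide, OO
Why: Bromine–lithium exchange, trapping with trimethyl borate and oxidation of the arylboronate by alkaline hydrogen peroxide (1,2-aryl shift from boron to oxygen), a nucleophilic oxidant that should leave the electron-rich chromene double bond untouched.

**Step 12**
Reactants: 9 2-[7-methoxy-5-(methoxymethoxy)-2,2-dimethylchroman-6-yl]-2-oxoacetaldehyde; 19 8-(methoxymethoxy)-2,2-dimethyl-2H-chromen-5-ol; 20 tert-butyl isocyanide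
Product: 23 [2-(tert-butylamino)-5-(methoxymethoxy)-7,7-dimethyl-7H-furo[2,3-f]chromen-3-yl][7-methoxy-5-(methoxymethoxy)-2,2-dimethylchroman-6-yl]methanone, via carbinol 21 (not isolated), via ortho-quinone methide 22 (not isolated)
Conditions: 9 (1.0 equiv), 19 (1.0 equiv), 20 (1.5 equiv), pyridinium p-toluenesulfonate (20 mol %), 4 Å MS, toluene, 80 °C
Reagents that add atoms: none
Why: Mild acid promotes ortho-hydroxyalkylation of phenol 19 at C6 by the aldehyde carbon of 9 (bond C3–C1'), and carbinol 21 loses water to the aroyl ortho-quinone methide 22; the isocyanide carbon adds to the methide carbon (bond C2–C3), the phenoxide oxygen closes on the nitrilium carbon (bond C2–O) and the 2-imino-2,3-dihydrobenzofuran tautomerises to the aromatic 2-aminobenzofuran. The closest known reaction type is the three-component phenol or naphthol, aldehyde and isocyanide synthesis of 2-aminobenzofurans, a formal [4+1] cycloaddition of an ortho-quinone methide, run here with an arylglyoxal as the aldehyde. The furan ring closes by 5-exo-dig attack of oxygen on the nitrilium ion after the intermolecular C–C bond formation, four ring atoms coming from 22 and one from 20. No stereocentre remains, because the carbinol carbon of 21 becomes sp2. Site selectivity on the phenol rests on C6 being its only free ortho carbon (C4a is substituted, the para carbon C8 carries the methoxymethoxy group) and being para to the pyran oxygen; the aldehyde should react in preference to the ketone, which is flanked by two ortho substituents and twisted out of conjugation. Both ortho oxygens of ring A are capped, so the quinone methide cannot be intercepted intramolecularly and is left to the isocyanide, which is present from the start.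

**Step 13**
Reactants: 23 [2-(tert-butylamino)-5-(methoxymethoxy)-7,7-dimethyl-7H-furo[2,3-f]chromen-3-yl][7-methoxy-5-(methoxymethoxy)-2,2-dimethylchroman-6-yl]methanone
Product: 25 5-O-methylformosanatin D, via deprotected aminobenzofuran 24 (not isolated)
Conditions: HCl (1.25 M in MeOH, anhydrous), THF, 50 °C
Reagents that add atoms: none
Why: Proposed new method: methanolic HCl removes both methoxymethyl ethers by acetal exchange and protonates the carbonyl oxygen of the 3-acyl-2-aminobenzofuran, a vinylogous carbamate, so that C2 becomes an amidinium-like electrophile; the only free ortho hydroxyl of ring A (next to the chroman methylene) adds to C2 through a six-membered transition state, and proton transfer to nitrogen with loss of tert-butylammonium chloride restores the furan and gives the 4-pyranone, the closest known reaction type being the acid-promoted cyclisation of 2-hydroxyaryl enaminones to chromones with loss of the amine; the methyl ether on the other ortho oxygen excludes the linear isomer, and because C2 carries the leaving group no coumestan can form.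

**Step 14**
Reactants: 25 5-O-methylformosanatin D
Product: 26 formosanatin D
Conditions: BCl3 (1 M in CH2Cl2, 3 equiv), CH2Cl2, −78 to −10 °C; MeOH, then aq NaHCO3
Reagents that add atoms: none
Why: Chelation-controlled ether cleavage in which BCl3 binds between the C4 carbonyl and the peri C5 methoxyl and chloride removes the methyl group, the standard selective demethylation of 5-methoxychromones, run cold and with limited reagent to spare the chromene and the tertiary alkyl aryl ethers.

**Compound list**
1 | 2,4,6-trihydroxyacetophenone | CC(=O)c1c(O)cc(O)cc1O | starting material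
2 | 3-chloro-3-methylbut-1-yne | CC(C)(Cl)C#C | starting material
3 | 1-[2,6-dihydroxy-4-(2-methylbut-3-yn-2-yloxy)phenyl]ethanone | CC(=O)c1c(O)cc(OC(C)(C)C#C)cc1O | intermediate
4 | 1-[2-hydroxy-6-methoxy-4-(2-methylbut-3-yn-2-yloxy)phenyl]ethanone | CC(=O)c1c(O)cc(OC(C)(C)C#C)cc1OC | intermediate
5 | 1-[2,4-dihydroxy-6-methoxy-3-(3-methylbuta-1,2-dien-1-yl)phenyl]ethanone (allenylphenol) | CC(=O)c1c(O)c(C=C=C(C)C)c(O)cc1OC | intermediate
6 | 1-(5-hydroxy-7-methoxy-2,2-dimethyl-2H-chromen-6-yl)ethanone | CC(=O)c1c(OC)cc2OC(C)(C)C=Cc2c1O | intermediate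
7 | 1-(5-hydroxy-7-methoxy-2,2-dimethylchroman-6-yl)ethanone | CC(=O)c1c(OC)cc2OC(C)(C)CCc2c1O | intermediate
8 | 1-[7-methoxy-5-(methoxymethoxy)-2,2-dimethylchroman-6-yl]ethanone | CC(=O)c1c(OC)cc2OC(C)(C)CCc2c1OCOC | intermediate
9 | 2-[7-methoxy-5-(methoxymethoxy)-2,2-dimethylchroman-6-yl]-2-oxoacetaldehyde (ring A arylglyoxal) | COCOc1c2CCC(C)(C)Oc2cc(OC)c1C(=O)C=O | intermediate
10 | 5-bromo-2-hydroxybenzaldehyde | O=Cc1cc(Br)ccc1O | starting material
11 | 5-bromo-2-(methoxymethoxy)benzaldehyde | COCOc1ccc(Br)cc1C=O | intermediate
12 | 5-bromo-2-(methoxymethoxy)phenyl formate | COCOc1ccc(Br)cc1OC=O | intermediate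
13 | 5-bromo-2-(methoxymethoxy)phenol | COCOc1ccc(Br)cc1O | intermediate
14 | 4-bromo-1-(methoxymethoxy)-2-(2-methylbut-3-yn-2-yloxy)benzene | COCOc1ccc(Br)cc1OC(C)(C)C#C | intermediate
15 | 3-bromo-6-(methoxymethoxy)-2-(3-methylbuta-1,2-dien-1-yl)phenol (allenylphenol) | COCOc1ccc(Br)c(C=C=C(C)C)c1O | intermediate
16 | 5-bromo-8-(methoxymethoxy)-2,2-dimethyl-2H-chromene | COCOc1ccc(Br)c2C=CC(C)(C)Oc12 | intermediate
17 | [8-(methoxymethoxy)-2,2-dimethyl-2H-chromen-5-yl]lithium | [Li]c1ccc(OCOC)c2OC(C)(C)C=Cc12 | intermediate
18 | dimethyl [8-(methoxymethoxy)-2,2-dimethyl-2H-chromen-5-yl]boronate | COCOc1ccc(B(OC)OC)c2C=CC(C)(C)Oc12 | intermediate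
19 | 8-(methoxymethoxy)-2,2-dimethyl-2H-chromen-5-ol (ring B chromenol) | COCOc1ccc(O)c2C=CC(C)(C)Oc12 | intermediate
20 | tert-butyl isocyanide | CC(C)(C)[N+]#[C-] | starting material
21 | 2-hydroxy-2-[5-hydroxy-8-(methoxymethoxy)-2,2-dimethyl-2H-chromen-6-yl]-1-[7-methoxy-5-(methoxymethoxy)-2,2-dimethylchroman-6-yl]ethanone (racemic carbinol) | COCOc1cc(C(O)C(=O)c3c(OC)cc4OC(C)(C)CCc4c3OCOC)c(O)c2C=CC(C)(C)Oc12 | intermediate
22 | 6-{2-[7-methoxy-5-(methoxymethoxy)-2,2-dimethylchroman-6-yl]-2-oxoethylidene}-8-(methoxymethoxy)-2,2-dimethyl-2H-chromen-5(6H)-one (aroyl ortho-quinone methide) | COCOC1=CC(=CC(=O)c3c(OC)cc4OC(C)(C)CCc4c3OCOC)C(=O)C2=C1OC(C)(C)C=C2 | intermediate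
23 | [2-(tert-butylamino)-5-(methoxymethoxy)-7,7-dimethyl-7H-furo[2,3-f]chromen-3-yl][7-methoxy-5-(methoxymethoxy)-2,2-dimethylchroman-6-yl]methanone (2-aminobenzofuran; furan oxygen on former C5 and furan C3 on former C6 of 19) | CC1(C)C=Cc2c(c(OCOC)cc3c2oc(NC(C)(C)C)c3C(=O)c2c(OCOC)c4CCC(C)(C)Oc4cc2OC)O1 | intermediate
24 | [2-(tert-butylamino)-5-hydroxy-7,7-dimethyl-7H-furo[2,3-f]chromen-3-yl](5-hydroxy-7-methoxy-2,2-dimethylchroman-6-yl)methanone | CC1(C)C=Cc2c(c(O)cc3c2oc(NC(C)(C)C)c3C(=O)c2c(O)c4CCC(C)(C)Oc4cc2OC)O1 | intermediate
25 | 5-O-methylformosanatin D (formosanatin D with OMe in place of the C5 hydroxyl) | CC1(C)C=Cc2c(c(O)cc3c2oc2oc4c5c(cc(OC)c4c(=O)c23)OC(C)(C)CC5)O1 | intermediate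
26 | formosanatin D | CC1(C)C=Cc2c(c(O)cc3c2oc2oc4c5c(cc(O)c4c(=O)c23)OC(C)(C)CC5)O1 | target

**Step count and risks**
Total: 14 steps. Longest linear sequence: 9 steps (steps 1–6, then 12–14); the ring B branch contributes 5 steps (7–11).

1. Step 13 (carries the label "Proposed new method:").
   - What may go wrong: methanol or adventitious water may add to the activated C2 faster than the ring A phenol, opening the aminofuran to a lactone and from there toward the coumestan series. The ammonium group may also fail to leave, so that prolonged heating lets the chromene double bond add methanol.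
   - Fallback (known chemistry, furan closed last by oxidation): it sets out from ketone 7 and chromenol 19 and returns at 25.
   - Ketone 7 is heated with N,N-dimethylformamide dimethyl acetal to give enaminone F1, which iodine in chloroform/pyridine cyclises on the free hydroxyl to 3-iodochromone F2.
   - Chromenol 19 is iodinated at its free ortho carbon (I2, morpholine, CH2Cl2) to iodophenol F3 and converted by Miyaura borylation (B2pin2, Pd(dppf)Cl2, KOAc, dioxane) into pinacol boronate F4.
   - Suzuki coupling of F2 with F4 (Pd(PPh3)4, Na2CO3, DME/H2O) should give 2'-hydroxyisoflavone F5.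
   - Dehydrogenative cyclisation of F5 with DDQ, the established route from 2'-hydroxyisoflavones to coumaronochromones, forms the C2–O bond and gives methoxymethyl ether F6; HCl in methanol then releases 25.

2. Step 12.
   - What may go wrong: the quinone methide may be consumed by a second molecule of phenol or by dimerisation before the isocyanide adds. Hydroxyalkylation may be too slow under an acid mild enough to spare the methoxymethyl ethers, or the isocyanide may be degraded by the acid.
   - Fallback (quinone methide released from an isolated precursor in the absence of acid and free phenol): it sets out from 9 and 19 and returns at 23.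
   - Phenylboronic acid templates the ortho-hydroxyalkylation of 19 by 9 (PhB(OH)2, cat. propionic acid, toluene, reflux with removal of water) and gives the cyclic phenylboronate of carbinol 21, benzodioxaborin F7.
   - Heating F7 with isocyanide 20 in toluene at 110 °C should release the ortho-quinone methide by cycloreversion, and [4+1] capture then gives 23.

3. Step 6.
   - What may go wrong: over-oxidation of the glyoxal to the arylglyoxylic acid, loss of the methoxymethyl ether under hot selenous acid, or sluggish enolisation of the twisted, doubly ortho-substituted ketone.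
   - Fallback (oxidative cleavage of a C=C bond instead of α-oxidation): it sets out from 8 and returns at 9.
   - Condensation of 8 with tert-butoxybis(dimethylamino)methane (neat, 100 °C) gives enaminone F8.
   - Cleavage of its C=C bond with singlet oxygen (O2, hν, tetraphenylporphyrin, CH2Cl2, −78 °C) should deliver 9 under neutral conditions.

**Further compounds**
F1 | step 13 | (E)-3-(dimethylamino)-1-(5-hydroxy-7-methoxy-2,2-dimethylchroman-6-yl)prop-2-en-1-one | CN(C)/C=C/C(=O)c1c(OC)cc2OC(C)(C)CCc2c1O
F2 | step 13 | 3-iodo-5-methoxychromone with the 2,2-dimethyldihydropyran fused at C7–C8 (pyran oxygen on C7) | COc1cc2OC(C)(C)CCc2c2occ(I)c(=O)c12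
F3 | step 13 | 6-iodo-8-(methoxymethoxy)-2,2-dimethyl-2H-chromen-5-ol | COCOc1cc(I)c(O)c2C=CC(C)(C)Oc12
F4 | step 13 | 8-(methoxymethoxy)-2,2-dimethyl-6-(4,4,5,5-tetramethyl-1,3,2-dioxaborolan-2-yl)-2H-chromen-5-ol | COCOc1cc(B3OC(C)(C)C(C)(C)O3)c(O)c2C=CC(C)(C)Oc12
F5 | step 13 | 2'-hydroxyisoflavone: chromone of F2 carrying on C3 the 5-hydroxy-8-(methoxymethoxy)-2,2-dimethyl-2H-chromen-6-yl group | COCOc1cc(-c3coc4c5CCC(C)(C)Oc5cc(OC)c4c3=O)c(O)c2C=CC(C)(C)Oc12
F6 | step 13 | 5'-O-(methoxymethyl)-5-O-methylformosanatin D | CC1(C)C=Cc2c(c(OCOC)cc3c2oc2oc4c5c(cc(OC)c4c(=O)c23)OC(C)(C)CC5)O1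
F7 | step 12 | cyclic phenylboronate of carbinol 21 (2-phenyl-4H-1,3,2-benzodioxaborin spanning the phenolic and carbinol oxygens) | COCOc1cc2C(C(=O)c3c(OC)cc4OC(C)(C)CCc4c3OCOC)OB(c3ccccc3)Oc2c2C=CC(C)(C)Oc12
F8 | step 6 | (E)-3-(dimethylamino)-1-[7-methoxy-5-(methoxymethoxy)-2,2-dimethylchroman-6-yl]prop-2-en-1-one | CN(C)/C=C/C(=O)c1c(OC)cc2OC(C)(C)CCc2c1OCOC
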